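The earlier runs and the new flask come from a simulation for substances that don't exist, and the scatter is random.

A leftover stands at the end of the dawn run. At 25.0 h the two products hold 31.9 % of the substrates charged, so 68.1 % has not become product, and yet the left-handed product reads 30.2 % at 20.0 h and 30.2 % at 25.0 h.

common to all: racemization catalyst 0.51 mol%
- dawn: left-handed substrate 0.11 M; right-handed substrate 0.11 M; coupling partner 2.2 equiv; precatalyst 0.58 mol%; run made earlier
- winter: left-handed substrate 0.17 M; right-handed substrate 0.17 M; coupling partner 2.2 equiv; precatalyst 0.58 mol%; run made earlier
- summer: left-handed substrate 0.076 M; right-handed substrate 0.076 M; coupling partner 2.2 equiv; precatalyst 0.87 mol%; run made earlier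
- flask: left-handed substrate 0.076 M; right-handed substrate 0.076 M; coupling partner 2.20 equiv; precatalyst 0.58 mol%; time 20 h

| run | time / h | left-handed product / % | right-handed product / % |
|---|---|---|---|
| dawn | 6.00 | 18.9 | 0.9 |
| dawn | 12.0 | 27.9 | 1.6 |
| dawn | 20.0 | 30.2 | 1.6 |
| dawn | 25.0 | 30.2 | 1.7 |
| winter | 2.00 | 9.6 | 0.5 |
| winter | 4.00 | 19.9 | 1.1 |
| winter | 10.0 | 30.1 | 1.8 |
| winter | 25.0 | 31.5 | 1.6 |
| summer | 3.00 | 8.1 | 0 |
| summer | 8.00 | 22.3 | 0.5 |
| summer | 15.0 | 31.0 | 1.3 |
| summer | 25.0 | 34.3 | 1.7 |

(each reading ± 0.3 percentage points)

- free catalyst is single-handed; left-handed substrate and right-handed substrate are mirror images of each other, charged as a racemate, each of them at the stated concentration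
- an excess is the difference of the two amounts in percent of their sum
- an excess is below zero if the other one leads

- excess of left-handed product over right-handed product in the product at 1.0 h
- excess of left-handed product over right-handed product in the product at 20 h
- part of the left-handed substrate and right-handed substrate charged together that has reacted at 20 h

The ledger here is kept for the coupling partner, taken as the limiting reagent although its charge is 1.10 mol per mol of the two substrates together. Each product is assumed to take one coupling partner. In the dawn run, 29.0 % of the charged coupling partner therefore stands in product at the last reading; this is the capture share φ, moles of both products per mole of coupling partner charged. The other entry, 71.0 %, is not shown by the readings: it is either still unbound or lost another way.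

The winter run, more concentrated at the same loading, reads φ = 30.1 %, close to dawn. The summer run, which differs from dawn in two settings, being more dilute and carrying more precatalyst, reads 32.7 % at its last reading, more than dawn. This reckoning guesses that part of the coupling partner goes to a drain beside coupling, but the readings do not prove it.

The flask has dawn's loading and equivalents at a lower concentration, so this reckoning carries dawn's φ over and enters an estimated ceiling of 31.9 % of the substrates charged. The conversion of the flask at 20 h is expected at or a little below that estimate.

The forecast gives an excess of left-handed product of 91 % at 1.0 h and 90 % at 20 h, with 31 % reacted at 20 h, and says of the stall “the catalyst is apparently dying rather than the substrate running out”. Its conversion lies near the ceiling, but its reading of the stall differs from this ledger.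

The flask gives an excess of left-handed product of 90.4 % at 1.0 h and 90.4 % at 20 h, with 29.4 % reacted at 20 h, so the forecast stands on all three.

    left-handed substrate + racemization catalyst ⇌ right-handed substrate + racemization catalyst, rate k1*[racemization catalyst]*[left-handed substrate] forward; the back reaction follows from the equilibrium constant (k = 44700 M⁻¹ h⁻¹)
    2 coupling partner → self-condensation product (k = 1.23 M⁻¹ h⁻¹)
    2 racemization catalyst ⇌ resting dimer, settled at all times (K = 6120 M⁻¹)
    precatalyst → free catalyst (k = 0.0737 h⁻¹)
    coupling partner + free catalyst + right-handed substrate → free catalyst + right-handed product (k = 439 M⁻² h⁻¹)
    coupling partner + free catalyst + left-handed substrate → free catalyst + left-handed product (k = 8710 M⁻² h⁻¹)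

At 20 h the flask keeps 2.0 % of its coupling partner against 71 % of its left-handed substrate. Its charge of coupling partner divides into φ = 26.7 % in product, 71.3 % in self-condensation product, counting two molecules of coupling partner in each molecule of it, and that remainder. A neighbour charged with 2.3 mol% of precatalyst, other charges held, reaches φ = 43.7 % and 48.1 % reacted, above the forecast's 31 %, with 0.045 % of its coupling partner left.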